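| flask | substrate | remark | time |
|---|---|---|---|
| south | 0.20 M | run made earlier |  |
| east | 0.82 M | run made earlier |  |
| flask | 0.41 M |  | 4.0 h |

| run | time / h | isomer of the product / % | intermediate B / % | intermediate C / % | target / % | substrate / % | intermediate A / % |
|---|---|---|---|---|---|---|---|
| south | 0.833 | 0 | 0 | 34 | 2 | 59 | 8 |
| south | 1.50 | 1 | 1 | 34 | 1 | 54 | 8 |
| south | 2.50 | 0 | 2 | 33 | 0 | 51 | 13 |
| south | 3.00 | 1 | 3 | 30 | 2 | 47 | 14 |
| south | 4.00 | 0 | 6 | 30 | 2 | 45 | 19 |
| east | 0.333 | 0 | 0 | 32 | 0 | 69 | 4 |
| east | 0.667 | 1 | 0 | 34 | 0 | 60 | 4 |
| east | 1.00 | 0 | 1 | 36 | 0 | 55 | 6 |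
| east | 2.00 | 0 | 2 | 36 | 0 | 54 | 10 |
| east | 4.00 | 2 | 3 | 28 | 0 | 46 | 18 |

(standard deviation of a reading: 1.5 percentage points)

- a species is counted by the substrate in it: one idle adduct counts as two
- amounts and yields of target count idle adduct too
- the earlier runs were read with a standard deviation of 1.5 percentage points
- reactions considered so far: substrate -> intermediate A; intermediate A -> intermediate B; substrate <-> intermediate C; intermediate B <-> target; substrate + target <-> idle adduct; target <-> isomer of the product
- in an amount of target, one idle adduct counts as one target
- a reading or a percentage of substrate is of its free form alone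

1. the species that holds most of what was charged as substrate, at 4.0 h (intermediate B / substrate / intermediate A / intermediate C / isomer of the product / target)
2. the largest share itself, whichever of these holds it, in percent of the substrate charged

- Start from a one-step world, where one exponential tells the whole story, then see why this flask needs a second number: intermediate C already reads 32% in the east run at 0.333 h, early against 4.0 h, while substrate keeps falling afterwards.
- Compare the two runs at 4.00 h: their charges differ by a factor of 4.10, yet substrate reads 45% and 46%. So treat the steps that matter as first-order and put the 0.41 M flask on the same percentage curve.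
- Treat substrate and intermediate C as a pre-equilibrium, and call them the pool. From those readings, the free share φ = c(substrate)/(c(substrate) + c(intermediate C)) comes to 61.1%.
- Let the pool decay as exp(−λt). Don't read λ from substrate and intermediate C: that is the weak link, because φ times that pool merely returns the substrate readings.
- Reforge λ from the other side: at 4.00 h, intermediate A, intermediate B, target and isomer of the product together average 25.0% over the two runs. Idle adduct has no column of its own, so the substrate bound in it stays out of this sum. This gives λ = 0.0719 h⁻¹, the drain constant, the pool's fractional loss per hour.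
- Commit for the flask at 4.0 h: φ·exp(−λt) gives substrate 45.8%, and intermediate C gets 29.2%, so substrate holds more than intermediate C or the whole downstream sum.
- The forecast, reckoned separately, says substrate at 45.5%, within 43.5% to 47.5%: “Substrate remains the largest holder, well ahead of C.”
- The flask gives substrate at 45.7%.

    substrate → intermediate A (k = 0.111 h⁻¹)
    intermediate A → intermediate B (k = 0.140 h⁻¹)
    substrate ⇌ intermediate C (K = 0.630, k = 1.89 h⁻¹)
    intermediate B ⇌ target (K = 22.7, k = 0.263 h⁻¹)
    substrate + target ⇌ idle adduct, settled at all times (K = 2.20 M⁻¹)
    target ⇌ isomer of the product (K = 1.30, k = 0.219 h⁻¹)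

- In this flask, substrate and intermediate C relax, both directions together, with a half-life of 0.142 h, short against 4.0 h and against the pool's half-life ln(2)/λ of 9.64 h. Substrate is 60.8% of the flask's pool at 4.0 h.
- Carry λ to the neighbour flask, charged like this one but read at 15 h: φ·exp(−λt) gives substrate 20.8%. The computed neighbour holds 20.8%.

The runs were generated by integration for an exercise, noise included.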